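**Strategy.** The target is a (7R,7′R,8S,8′S)-syringaresinol whose two phenols carry guaiacylglycerol 8-O-4 arms. Everything rests on cutting the furo[3,4-c]furan at C7–C8 and C8′–C7′. C8 and C8′ each bear one benzylic C–O carbon and one CH2O carbon, which is C4 and C3 of a 5-alkoxybutenolide. In one operation a lithiated aryl dithiane adds to C4 of the (5S)-menthyloxybutenolide and the enolate is trapped by a second aldehyde. This fixes C8/C8′ trans and delivers two differently masked syringyl rings. The precursors are the TIPS-protected syringyl dithiane, the butenolide and syringaldehyde pivalate. The arms are then built by auxiliary-controlled aldol reactions.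

Key step: step 6

Remark on numbering: lignan locants are used (C7/C7′ benzylic, C8/C8′, C9/C9′ oxymethylene; the same locants inside each arm). Ring A is the syringyl ring from the dithiane, ring B the one from the aldehyde. G1 is the erythro (7S,8R) arm on ring B, G2 the threo (7R,8R) unit on ring A, G3 the erythro (7R,8S) unit on the 4-O of G2.

Remark on protecting groups: ring A is carried as a TIPS ether (stable to BuLi, LiAlH4, acid and carbonate; removed late by fluoride). Ring B is carried as a pivalate, which LiAlH4 removes in step 8, so the two core phenols are freed at different times without extra steps and both are orthogonal to the benzyl ethers removed last.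

Assumption: 17, 19, 25 and 26 are bought; the carbinol centres C7/C7′ of 13–15 are epimer mixtures and are written without configuration.

Step 1
Reactants: 1 furfural
Product: 3 5-hydroxyfuran-2(5H)-one (racemic), via furan endoperoxide 2 (not isolated)
Conditions: O2, hν (visible), rose bengal (cat.), MeOH, rt
Reagents that add atoms: dioxygen, O=O
Why: Dye-sensitised singlet-oxygen [4+2] photooxygenation of the furan gives endoperoxide 2, which methanol opens with loss of the formyl carbon as methyl formate; the lactol centre is racemic and is corrected in step 2.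

Step 2
Reactants: 3 5-hydroxyfuran-2(5H)-one; 4 (+)-menthol
Product: 5 (5S)-5-[(1S,2R,5S)-menthyloxy]furan-2(5H)-one
Conditions: CSA (cat.), toluene, reflux, Dean–Stark; crystallise from petroleum ether, re-equilibrate mother liquor with acid
Reagents that add atoms: none
Why: Acid-catalysed acetalisation of the lactol gives both C5 epimers, which interconvert through the oxocarbenium ion while the (5S)-epimer crystallises, so the acetal centre is set by crystallisation-induced diastereomer transformation.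

Step 3
Reactants: 6 syringaldehyde; 7 propane-1,3-dithiol
Product: 8 4-(1,3-dithian-2-yl)-2,6-dimethoxyphenol
Conditions: BF3·OEt2 (cat.), CH2Cl2, 0 °C to rt
Reagents that add atoms: none
Why: Lewis-acid dithioacetalisation of an aryl aldehyde, which tolerates the free phenol.

Step 4
Reactants: 8 4-(1,3-dithian-2-yl)-2,6-dimethoxyphenol
Product: 9 2-[3,5-dimethoxy-4-(triisopropylsilyloxy)phenyl]-1,3-dithiane
Conditions: TIPSOTf, 2,6-lutidine, CH2Cl2, 0 °C to rt
Reagents that add atoms: triisopropylsilyl trifluoromethanesulfonate, CC(C)[Si](C(C)C)(C(C)C)OS(=O)(=O)C(F)(F)F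
Why: O-silylation of the hindered phenol with the reactive silyl triflate gives an ether with no acidic site to compete with the dithiane C–H in step 6.

Step 5
Reactants: 6 syringaldehyde
Product: 10 4-formyl-2,6-dimethoxyphenyl pivalate
Conditions: PivCl, Et3N, DMAP (cat.), CH2Cl2, 0 °C to rt
Reagents that add atoms: pivaloyl chloride, CC(C)(C)C(=O)Cl
Why: O-acylation of the acidic phenol gives a hindered ester, flanked by two methoxy groups, that should resist a lithium enolate at −78 °C.

Step 6
Reactants: 9 2-[3,5-dimethoxy-4-(triisopropylsilyloxy)phenyl]-1,3-dithiane; 5 (5S)-5-menthyloxyfuran-2(5H)-one; 10 4-formyl-2,6-dimethoxyphenyl pivalate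
Product: 13 (3R,4S,5S)-3-[hydroxy(3,5-dimethoxy-4-pivaloyloxyphenyl)methyl]-4-{2-[3,5-dimethoxy-4-(triisopropylsilyloxy)phenyl]-1,3-dithian-2-yl}-5-[(1S,2R,5S)-menthyloxy]dihydrofuran-2(3H)-one (carbinol epimers), via lithiated dithiane 11 (not isolated), via lithium enolate 12 (not isolated)
Conditions: n-BuLi, THF, −78 to −20 °C; 5, −78 °C; 10, −78 °C; AcOH/THF quench at −78 °C
Reagents that add atoms: none
Why: n-BuLi removes the dithiane C2–H to give the aryl- and sulfur-stabilised anion 11, which adds in Michael fashion to C4 of butenolide 5 to give lithium enolate 12, and 12 adds to the formyl group of 10 in an aldol reaction (tandem conjugate addition–aldol, the established reactivity of lithiated aryl dithioacetals with 5-alkoxy-2(5H)-furanones). No ring is closed; the two skeletal bonds C7–C8 and C8′–C7′ and three stereocentres are formed. The C4 centre (C8) is controlled by the C5 acetal, whose menthyloxy group shields one face so that the anion enters anti to it; the C3 centre (C8′) is controlled by the new bulky C4 dithianyl group, the aldehyde approaching the enolate anti to it, which should give the 3,4-trans-4,5-trans lactone. The carbinol centre is not controlled and need not be, because it passes through a planar benzylic cation in step 9. The step needs 1,4- over 1,2-addition and trapping before any proton transfer: the soft, hindered, delocalised anion should secure the first, and a non-enolisable aldehyde added at −78 °C with a cold acidic quench the second. The pivalate and the TIPS ether should be inert to the enolate at this temperature.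

Step 7
Reactants: 13 tandem adduct
Product: 14 (3R,4S,5S)-3-[hydroxy(3,5-dimethoxy-4-pivaloyloxyphenyl)methyl]-4-[3,5-dimethoxy-4-(triisopropylsilyloxy)benzoyl]-5-[(1S,2R,5S)-menthyloxy]dihydrofuran-2(3H)-one
Conditions: HgO, BF3·OEt2, THF/H2O, rt
Reagents that add atoms: water, O
Why: Thiophile-assisted hydrolysis of the dithioacetal unmasks the C7 aryl ketone while lactone, acetal, silyl ether and pivalate are stable, and C4, now alpha to the ketone, already holds its more stable all-trans arrangement.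

Step 8
Reactants: 14 keto lactone
Product: 15 (2S,3S)-1-[3,5-dimethoxy-4-(triisopropylsilyloxy)phenyl]-4-(4-hydroxy-3,5-dimethoxyphenyl)-2,3-bis(hydroxymethyl)butane-1,4-diol (C1/C4 epimers)
Conditions: LiAlH4, THF, 0 °C to rt; Rochelle salt work-up
Reagents that add atoms: none
Why: Exhaustive hydride reduction converts the ketone to the C7 carbinol, opens the lactone to the C9′ alcohol, releases the hemiacetal that collapses with loss of menthol to an aldehyde reduced to the C9 alcohol, and cleaves the pivalate to the ring B phenol, all without touching C8/C8′.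

Step 9
Reactants: 15 pentaol
Product: 16 4-[(1R,3aS,4R,6aS)-4-(3,5-dimethoxy-4-triisopropylsilyloxyphenyl)tetrahydro-1H,3H-furo[3,4-c]furan-1-yl]-2,6-dimethoxyphenol (mono-TIPS ether of (−)-syringaresinol)
Conditions: CSA (0.1 equiv), CH2Cl2/THF, 0 °C to rt, stopped when the monocyclic intermediates are consumed
Reagents that add atoms: none
Why: Acid-catalysed double cyclodehydration in which each benzylic carbinol ionises (ring B through its para-quinone methide, ring A through the aryl-stabilised cation) and is captured 5-exo-trig by the CH2OH on the other carbon of the C8–C8′ bond, so the carbinol configuration is erased and each aryl group should settle exo, trans to its neighbouring ring-fusion substituent (7R,7′R), as dictated by the fixed 8S,8′S pair.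

Step 10
Reactants: 16 mono-TIPS syringaresinol; 17 (S)-4-benzyl-3-(chloroacetyl)oxazolidin-2-one
Product: 18 ring B O-{2-[(S)-4-benzyl-2-oxooxazolidin-3-yl]-2-oxoethyl} ether of 16
Conditions: K2CO3, NaI (cat.), acetone, 50 °C
Reagents that add atoms: none
Why: Williamson etherification of the phenoxide at the doubly activated CH2–Cl (iodide catalysis), where SN2 at carbon should outrun attack at the imide carbonyl and the silyl ether is stable to carbonate in acetone.

Step 11
Reactants: 18 ring B aryloxyacetyl imide; 19 4-benzyloxy-3-methoxybenzaldehyde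
Product: 21 (4S)-4-benzyl-3-[(2S,3R)-3-(4-benzyloxy-3-methoxyphenyl)-3-hydroxy-2-(ring B aryloxy)propanoyl]oxazolidin-2-one on the core of 16, via boron enolate 20 (not isolated)
Conditions: Bu2BOTf, iPr2NEt, CH2Cl2, −78 to 0 °C; 19, −78 to 0 °C; pH 7 buffer, MeOH, H2O2, 0 °C
Reagents that add atoms: none
Why: Evans syn-aldol in which the (Z)-dibutylboron enolate 20 reacts through a closed chair transition state on the enolate face remote from the benzyl group of the (S)-auxiliary, setting C8 and C7 of G1 together as the syn (2S,3R) adduct, which is the (7R,8R)-threo arrangement.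

Step 12
Reactants: 21 syn aldol adduct
Product: 22 ring B (1R,2R)-1-(4-benzyloxy-3-methoxyphenyl)-1,3-dihydroxypropan-2-yl ether of 16 (threo diol)
Conditions: LiBH4, THF, H2O (1 equiv), 0 °C
Reagents that add atoms: none
Why: Reductive removal of the auxiliary by hydride attack at the exocyclic imide carbonyl gives the primary C9 alcohol without touching C7/C8, and aryl silyl and benzyl ethers are inert.

Step 13
Reactants: 22 threo diol
Product: 23 ring B (1S,2R)-1-(4-benzyloxy-3-methoxyphenyl)-1,3-bis(4-nitrobenzoyloxy)propan-2-yl ether of 16 (erythro diester)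
Conditions: PPh3, DIAD, 4-nitrobenzoic acid (3 equiv each), THF, 0 °C to rt
Reagents that add atoms: 4-nitrobenzoic acid, O=C(O)c1ccc(cc1)[N+](=O)[O-]
Why: Double Mitsunobu esterification acylates the primary C9–OH and displaces the secondary benzylic C7–OH by carboxylate with SN2 inversion (7R to 7S), so threo becomes the erythro (7S,8R) arm and both hydroxyls are masked for the next arm, the beta-aryloxy group disfavouring ionisation.

Step 14
Reactants: 23 erythro diester
Product: 24 ring A phenol of 23 (TIPS removed)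
Conditions: TBAF, AcOH (1:1), THF, 0 °C
Reagents that add atoms: none
Why: Fluoride cleavage of the aryl silyl ether, buffered with acetic acid so that the activated esters are not attacked, frees the second core phenol.

Step 15
Reactants: 25 (E)-isoeugenol; 26 (R)-4-benzyl-3-(chloroacetyl)oxazolidin-2-one
Product: 27 (4R)-4-benzyl-3-{2-[2-methoxy-4-((E)-prop-1-enyl)phenoxy]acetyl}oxazolidin-2-one
Conditions: K2CO3, NaI (cat.), acetone, 50 °C
Reagents that add atoms: none
Why: Williamson etherification as in step 10, with the propenyl group serving as a formyl group that is blind to the aldol, reduction and Mitsunobu steps.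

Step 16
Reactants: 27 isoeugenyl oxyacetyl imide; 19 4-benzyloxy-3-methoxybenzaldehyde
Product: 29 (4R)-4-benzyl-3-[(2R,3S)-3-(4-benzyloxy-3-methoxyphenyl)-3-hydroxy-2-(2-methoxy-4-((E)-prop-1-enyl)phenoxy)propanoyl]oxazolidin-2-one, via boron enolate 28 (not isolated)
Conditions: Bu2BOTf, iPr2NEt, CH2Cl2, −78 to 0 °C; 19, −78 to 0 °C; pH 7 buffer, MeOH, H2O2, 0 °C
Reagents that add atoms: none
Why: Evans syn-aldol with the (R)-auxiliary, which should give the mirror-image facial sense and hence the (2R,3S) adduct, the (7S,8S)-threo precursor of G3.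

Step 17
Reactants: 29 syn aldol adduct
Product: 30 (1S,2S)-1-(4-benzyloxy-3-methoxyphenyl)-2-[2-methoxy-4-((E)-prop-1-enyl)phenoxy]propane-1,3-diol
Conditions: LiBH4, THF, H2O (1 equiv), 0 °C
Reagents that add atoms: none
Why: Reductive removal of the auxiliary to the primary alcohol, which leaves the alkene and both stereocentres untouched.

Step 18
Reactants: 30 threo diol
Product: 31 (1R,2S)-1-(4-benzyloxy-3-methoxyphenyl)-2-[2-methoxy-4-((E)-prop-1-enyl)phenoxy]propane-1,3-diyl bis(4-nitrobenzoate)
Conditions: PPh3, DIAD, 4-nitrobenzoic acid (3 equiv each), THF, 0 °C to rt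
Reagents that add atoms: 4-nitrobenzoic acid, O=C(O)c1ccc(cc1)[N+](=O)[O-]
Why: Double Mitsunobu esterification with SN2 inversion at the benzylic carbinol (7S to 7R) should give the erythro (7R,8S) unit G3 in ester-protected form.

Step 19
Reactants: 31 erythro diester
Product: 32 4-{[(1R,2S)-1-(4-benzyloxy-3-methoxyphenyl)-1,3-bis(4-nitrobenzoyloxy)propan-2-yl]oxy}-3-methoxybenzaldehyde
Conditions: K2OsO4·2H2O (cat.), NaIO4, 2,6-lutidine, dioxane/H2O, rt
Reagents that add atoms: sodium periodate, [Na+].[O-]I(=O)(=O)=O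
Why: Lemieux–Johnson oxidative cleavage (catalytic osmylation of the electron-rich styrene double bond, then periodate cleavage of the diol) unveils the aryl aldehyde without affecting esters, benzyl ether or stereocentres.

Step 20
Reactants: 24 ring A phenol; 17 (S)-4-benzyl-3-(chloroacetyl)oxazolidin-2-one
Product: 33 ring A O-{2-[(S)-4-benzyl-2-oxooxazolidin-3-yl]-2-oxoethyl} ether of 24
Conditions: K2CO3, NaI (cat.), acetone, 50 °C
Reagents that add atoms: none
Why: Williamson etherification as in step 10, the 4-nitrobenzoates being stable to anhydrous carbonate in acetone.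

Step 21
Reactants: 33 ring A aryloxyacetyl imide; 32 aldehyde carrying G3
Product: 35 (4S)-4-benzyl-3-[(2S,3R)-3-hydroxy-3-{3-methoxy-4-[(G3 diester)oxy]phenyl}-2-(ring A aryloxy)propanoyl]oxazolidin-2-one on the core of 24, via boron enolate 34 (not isolated)
Conditions: Bu2BOTf, iPr2NEt, CH2Cl2, −78 to 0 °C; 32, −78 to 0 °C; pH 7 buffer, MeOH, H2O2, 0 °C
Reagents that add atoms: none
Why: Evans syn-aldol of the (Z)-boron enolate 34, in which the (S)-auxiliary again should fix the (7R,8R)-threo unit G2 while the remote stereocentres of the aldehyde have no say and the aryl esters are inert to a boron enolate.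

Step 22
Reactants: 35 aldol adduct
Product: 36 bis(O-benzyl) ether of the target at the phenols of G1 and G3 (hexaol)
Conditions: LiBH4 (excess), THF/MeOH, 0 °C to rt
Reagents that add atoms: none
Why: Borohydride reduction removes the auxiliary to give the C9 alcohol of G2 and reductively cleaves all four 4-nitrobenzoates in the same operation, leaving nitro-free product, aryl ethers, the furofuran and every stereocentre untouched.

Step 23
Reactants: 36 bis(O-benzyl) hexaol
Product: 37 target CNP0316493.1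
Conditions: H2 (1 atm), 10% Pd/C, EtOAc/MeOH, rt, stopped after two equivalents of H2
Reagents that add atoms: none
Why: Catalytic hydrogenolysis of the two aryl benzyl ethers under neutral conditions, where aryl O–benzyl bonds cleave much faster than the benzylic C–O bonds of the furofuran and of the arm carbinols, should release the target with all ten stereocentres intact.

**Compound list**

1 | furfural | O=Cc1ccco1 | starting material
2 | furfural endoperoxide, 2,3,7-trioxabicyclo[2.2.1]hept-5-ene-1-carbaldehyde | O=CC12OOC(C=C1)O2 | intermediate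
3 | 5-hydroxyfuran-2(5H)-one (racemic) | O=C1C=CC(O)O1 | intermediate
4 | (+)-menthol, (1S,2R,5S) | C[C@H]1CC[C@@H]([C@H](C1)O)C(C)C | starting material
5 | (5S)-5-[(1S,2R,5S)-menthyloxy]furan-2(5H)-one | O=C1C=C[C@@H](O[C@H]2C[C@@H](C)CC[C@@H]2C(C)C)O1 | intermediate
6 | syringaldehyde | COc1cc(C=O)cc(OC)c1O | starting material
7 | propane-1,3-dithiol | SCCCS | starting material
8 | 4-(1,3-dithian-2-yl)-2,6-dimethoxyphenol | COc1cc(C2SCCCS2)cc(OC)c1O | intermediate
9 | 2-[3,5-dimethoxy-4-(triisopropylsilyloxy)phenyl]-1,3-dithiane | COc1cc(C2SCCCS2)cc(OC)c1O[Si](C(C)C)(C(C)C)C(C)C | intermediate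
10 | 4-formyl-2,6-dimethoxyphenyl pivalate | COc1cc(C=O)cc(OC)c1OC(=O)C(C)(C)C | intermediate
11 | 2-lithio derivative of 9 | [Li]C1(c2cc(OC)c(O[Si](C(C)C)(C(C)C)C(C)C)c(OC)c2)SCCCS1 | intermediate
12 | lithium enolate of the 4,5-trans Michael adduct | [Li]OC1=C[C@H](C2(c3cc(OC)c(O[Si](C(C)C)(C(C)C)C(C)C)c(OC)c3)SCCCS2)[C@@H](O[C@H]2C[C@@H](C)CC[C@@H]2C(C)C)O1 | intermediate
13 | (3R,4S,5S) tandem adduct: aryl carbinol at C3, aryl dithiane at C4, menthyloxy at C5 (carbinol epimers) | O=C1[C@@H](C(O)c2cc(OC)c(OC(=O)C(C)(C)C)c(OC)c2)[C@H](C2(c3cc(OC)c(O[Si](C(C)C)(C(C)C)C(C)C)c(OC)c3)SCCCS2)[C@@H](O[C@H]2C[C@@H](C)CC[C@@H]2C(C)C)O1 | intermediate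
14 | (3R,4S,5S) keto lactone | O=C1[C@@H](C(O)c2cc(OC)c(OC(=O)C(C)(C)C)c(OC)c2)[C@H](C(=O)c2cc(OC)c(O[Si](C(C)C)(C(C)C)C(C)C)c(OC)c2)[C@@H](O[C@H]2C[C@@H](C)CC[C@@H]2C(C)C)O1 | intermediate
15 | (2S,3S)-2,3-bis(hydroxymethyl)butane-1,4-diol with ring A (TIPS ether) at C1 and ring B (free phenol) at C4 | OC(c1cc(OC)c(O[Si](C(C)C)(C(C)C)C(C)C)c(OC)c1)[C@H](CO)[C@@H](CO)C(O)c1cc(OC)c(O)c(OC)c1 | intermediate
16 | mono-TIPS ether of (7R,7′R,8S,8′S)-syringaresinol | COc1cc([C@@H]2OC[C@@H]3[C@H]2CO[C@H]3c2cc(OC)c(O)c(OC)c2)cc(OC)c1O[Si](C(C)C)(C(C)C)C(C)C | intermediate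
17 | (S)-4-benzyl-3-(chloroacetyl)oxazolidin-2-one | O=C(CCl)N1[C@@H](Cc2ccccc2)COC1=O | starting material
18 | ring B aryloxyacetyl imide of 16 | COc1cc([C@@H]2OC[C@@H]3[C@H]2CO[C@H]3c2cc(OC)c(OCC(=O)N3[C@@H](Cc4ccccc4)COC3=O)c(OC)c2)cc(OC)c1O[Si](C(C)C)(C(C)C)C(C)C | intermediate
19 | 4-benzyloxy-3-methoxybenzaldehyde | O=Cc1ccc(OCc2ccccc2)c(OC)c1 | starting material
20 | (Z)-dibutylboron enolate of 18 | COc1cc([C@@H]2OC[C@@H]3[C@H]2CO[C@H]3c2cc(OC)c(O/C=C(\OB(CCCC)CCCC)N3[C@@H](Cc4ccccc4)COC3=O)c(OC)c2)cc(OC)c1O[Si](C(C)C)(C(C)C)C(C)C | intermediate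
21 | ring B (2S,3R) syn aldol adduct | COc1cc([C@@H]2OC[C@@H]3[C@H]2CO[C@H]3c2cc(OC)c(O[C@H](C(=O)N3[C@@H](Cc4ccccc4)COC3=O)[C@H](O)c3ccc(OCc4ccccc4)c(OC)c3)c(OC)c2)cc(OC)c1O[Si](C(C)C)(C(C)C)C(C)C | intermediate
22 | ring B (7R,8R)-threo diol arm, ring A TIPS | COc1cc([C@@H]2OC[C@@H]3[C@H]2CO[C@H]3c2cc(OC)c(O[C@H](CO)[C@H](O)c3ccc(OCc4ccccc4)c(OC)c3)c(OC)c2)cc(OC)c1O[Si](C(C)C)(C(C)C)C(C)C | intermediate
23 | ring B (7S,8R)-erythro bis(4-nitrobenzoate) arm, ring A TIPS | COc1cc([C@@H]2OC[C@@H]3[C@H]2CO[C@H]3c2cc(OC)c(O[C@H](COC(=O)c3ccc(cc3)[N+](=O)[O-])[C@@H](OC(=O)c3ccc(cc3)[N+](=O)[O-])c3ccc(OCc4ccccc4)c(OC)c3)c(OC)c2)cc(OC)c1O[Si](C(C)C)(C(C)C)C(C)C | intermediate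
24 | ring A phenol with ring B erythro diester arm | COc1cc([C@@H]2OC[C@@H]3[C@H]2CO[C@H]3c2cc(OC)c(O[C@H](COC(=O)c3ccc(cc3)[N+](=O)[O-])[C@@H](OC(=O)c3ccc(cc3)[N+](=O)[O-])c3ccc(OCc4ccccc4)c(OC)c3)c(OC)c2)cc(OC)c1O | intermediate
25 | (E)-isoeugenol | C/C=C/c1ccc(O)c(OC)c1 | starting material
26 | (R)-4-benzyl-3-(chloroacetyl)oxazolidin-2-one | O=C(CCl)N1[C@H](Cc2ccccc2)COC1=O | starting material
27 | (4R)-4-benzyl-3-{2-[2-methoxy-4-((E)-prop-1-enyl)phenoxy]acetyl}oxazolidin-2-one | C/C=C/c1ccc(OCC(=O)N2[C@H](Cc3ccccc3)COC2=O)c(OC)c1 | intermediate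
28 | (Z)-dibutylboron enolate of 27 | C/C=C/c1ccc(O/C=C(\OB(CCCC)CCCC)N2[C@H](Cc3ccccc3)COC2=O)c(OC)c1 | intermediate
29 | (2R,3S) syn aldol adduct of 27 and 19 | C/C=C/c1ccc(O[C@@H](C(=O)N2[C@H](Cc3ccccc3)COC2=O)[C@@H](O)c2ccc(OCc3ccccc3)c(OC)c2)c(OC)c1 | intermediate
30 | (1S,2S)-threo diol | C/C=C/c1ccc(O[C@@H](CO)[C@@H](O)c2ccc(OCc3ccccc3)c(OC)c2)c(OC)c1 | intermediate
31 | (1R,2S)-erythro bis(4-nitrobenzoate) | C/C=C/c1ccc(O[C@@H](COC(=O)c2ccc(cc2)[N+](=O)[O-])[C@H](OC(=O)c2ccc(cc2)[N+](=O)[O-])c2ccc(OCc3ccccc3)c(OC)c2)c(OC)c1 | intermediate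
32 | aldehyde carrying protected G3 | O=Cc1ccc(O[C@@H](COC(=O)c2ccc(cc2)[N+](=O)[O-])[C@H](OC(=O)c2ccc(cc2)[N+](=O)[O-])c2ccc(OCc3ccccc3)c(OC)c2)c(OC)c1 | intermediate
33 | ring A aryloxyacetyl imide with ring B erythro diester arm | COc1cc([C@@H]2OC[C@@H]3[C@H]2CO[C@H]3c2cc(OC)c(O[C@H](COC(=O)c3ccc(cc3)[N+](=O)[O-])[C@@H](OC(=O)c3ccc(cc3)[N+](=O)[O-])c3ccc(OCc4ccccc4)c(OC)c3)c(OC)c2)cc(OC)c1OCC(=O)N1[C@@H](Cc2ccccc2)COC1=O | intermediate
34 | (Z)-dibutylboron enolate of 33 | COc1cc([C@@H]2OC[C@@H]3[C@H]2CO[C@H]3c2cc(OC)c(O[C@H](COC(=O)c3ccc(cc3)[N+](=O)[O-])[C@@H](OC(=O)c3ccc(cc3)[N+](=O)[O-])c3ccc(OCc4ccccc4)c(OC)c3)c(OC)c2)cc(OC)c1O/C=C(\OB(CCCC)CCCC)N1[C@@H](Cc2ccccc2)COC1=O | intermediate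
35 | ring A (2S,3R) syn aldol adduct carrying protected G3, ring B erythro diester arm | COc1cc([C@@H]2OC[C@@H]3[C@H]2CO[C@H]3c2cc(OC)c(O[C@H](COC(=O)c3ccc(cc3)[N+](=O)[O-])[C@@H](OC(=O)c3ccc(cc3)[N+](=O)[O-])c3ccc(OCc4ccccc4)c(OC)c3)c(OC)c2)cc(OC)c1O[C@H](C(=O)N1[C@@H](Cc2ccccc2)COC1=O)[C@H](O)c1ccc(O[C@@H](COC(=O)c2ccc(cc2)[N+](=O)[O-])[C@H](OC(=O)c2ccc(cc2)[N+](=O)[O-])c2ccc(OCc3ccccc3)c(OC)c2)c(OC)c1 | intermediate
36 | target with the phenols of G1 and G3 as benzyl ethers | COc1cc([C@@H]2OC[C@@H]3[C@H]2CO[C@H]3c2cc(OC)c(O[C@H](CO)[C@@H](O)c3ccc(OCc4ccccc4)c(OC)c3)c(OC)c2)cc(OC)c1O[C@H](CO)[C@H](O)c1ccc(O[C@@H](CO)[C@H](O)c2ccc(OCc3ccccc3)c(OC)c2)c(OC)c1 | intermediate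
37 | CNP0316493.1 | COc1cc([C@@H](O)[C@H](CO)Oc2ccc([C@@H](O)[C@@H](CO)Oc3c(OC)cc([C@@H]4OC[C@@H]5[C@H]4CO[C@H]5c4cc(OC)c(O[C@H](CO)[C@@H](O)c5ccc(O)c(OC)c5)c(OC)c4)cc3OC)cc2OC)ccc1O | target

**Step count.** Total: 23 steps. Longest linear sequence: 15 steps (1, 2, 6–14, 20–23); the aldehyde branch (15–19) joins at step 21.

**Steps most likely to fail**

Step 6. The lactone enolate may be quenched by proton transfer before the aldehyde reacts, or the aldolate may revert on work-up, so that only the simple Michael product is obtained. The fallback separates the two bond formations. It sets out from 9 and 5: the lithiated dithiane is added to 5 at −78 °C and quenched with acetic acid to give the (4S,5S) Michael adduct lactone F1, which is purified. F1 is then deprotonated with LDA in THF at −78 °C, transmetalated with ZnCl2 and treated with 10, so that the aldol can be tuned on its own. The route is rejoined at 13.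

Step 13 (the same operation recurs in step 18). Substitution at the electron-rich benzylic carbinol may lose fidelity, through ionisation of the oxyphosphonium ion with partial retention or through elimination to the enol ether. The fallback inverts C7 by oxidation and chelation-controlled reduction. It sets out from 22: the primary hydroxyl is silylated (TBSCl, imidazole, DMF) to give the threo 9-O-TBS ether F4. Dess–Martin periodinane with NaHCO3 gives the alpha-aryloxy ketone F5. Zn(BH4)2 in Et2O at −30 °C, through the five-membered chelate of the ketone and aryloxy oxygens, should deliver hydride to give the erythro alcohol F6. AcOH/THF/H2O removes the primary silyl group without touching the aryl TIPS ether to give the erythro diol F7. Acylation with 4-nitrobenzoyl chloride, pyridine and DMAP returns to the route at 23.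

Step 9. The rings close through benzylic cations, and the silylated ring A carbinol ionises less readily than the phenolic ring B carbinol. Acid strong enough to close the second ring may therefore reopen the first and let C7/C7′ drift toward the 7-epi series, or leave a 7,7′-epoxy tetrahydrofuran behind. The fallback lets both closures run through quinone methides and restores the differentiation afterwards. It sets out from 15: TBAF removes the silyl group to give the bis-phenolic tetraol F2. Very mild acid (Amberlyst-15, THF, rt) should close both rings through the two para-quinone methides to give (−)-syringaresinol F3. Because F3 is C2-symmetric its two phenols are equivalent, so monosilylation with one equivalent of TIPSOTf and 2,6-lutidine at −40 °C, with recycling of diol and bis-ether, returns to the route at 16.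

**Further compounds**

F1 | step 6 | (4S,5S)-4-{2-[3,5-dimethoxy-4-(triisopropylsilyloxy)phenyl]-1,3-dithian-2-yl}-5-[(1S,2R,5S)-menthyloxy]dihydrofuran-2(3H)-one | O=C1C[C@H](C2(c3cc(OC)c(O[Si](C(C)C)(C(C)C)C(C)C)c(OC)c3)SCCCS2)[C@@H](O[C@H]2C[C@@H](C)CC[C@@H]2C(C)C)O1
F2 | step 9 | (2S,3S)-1,4-bis(4-hydroxy-3,5-dimethoxyphenyl)-2,3-bis(hydroxymethyl)butane-1,4-diol (C1/C4 epimers) | OC(c1cc(OC)c(O)c(OC)c1)[C@H](CO)[C@@H](CO)C(O)c1cc(OC)c(O)c(OC)c1
F3 | step 9 | (−)-syringaresinol, (7R,7′R,8S,8′S) | COc1cc([C@@H]2OC[C@@H]3[C@H]2CO[C@H]3c2cc(OC)c(O)c(OC)c2)cc(OC)c1O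
F4 | step 13 | threo 9-O-TBS ether of 22 | COc1cc([C@@H]2OC[C@@H]3[C@H]2CO[C@H]3c2cc(OC)c(O[C@H](CO[Si](C)(C)C(C)(C)C)[C@H](O)c3ccc(OCc4ccccc4)c(OC)c3)c(OC)c2)cc(OC)c1O[Si](C(C)C)(C(C)C)C(C)C
F5 | step 13 | (8R) alpha-aryloxy aryl ketone, 9-O-TBS | COc1cc([C@@H]2OC[C@@H]3[C@H]2CO[C@H]3c2cc(OC)c(O[C@H](CO[Si](C)(C)C(C)(C)C)C(=O)c3ccc(OCc4ccccc4)c(OC)c3)c(OC)c2)cc(OC)c1O[Si](C(C)C)(C(C)C)C(C)C
F6 | step 13 | (7S,8R)-erythro alcohol, 9-O-TBS | COc1cc([C@@H]2OC[C@@H]3[C@H]2CO[C@H]3c2cc(OC)c(O[C@H](CO[Si](C)(C)C(C)(C)C)[C@@H](O)c3ccc(OCc4ccccc4)c(OC)c3)c(OC)c2)cc(OC)c1O[Si](C(C)C)(C(C)C)C(C)C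
F7 | step 13 | (7S,8R)-erythro diol, ring A TIPS | COc1cc([C@@H]2OC[C@@H]3[C@H]2CO[C@H]3c2cc(OC)c(O[C@H](CO)[C@@H](O)c3ccc(OCc4ccccc4)c(OC)c3)c(OC)c2)cc(OC)c1O[Si](C(C)C)(C(C)C)C(C)C
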